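**Retrosynthetic overview**
1. The oxepane is closed last, by the C3 hydroxyl displacing a C16 triflate; C16–OH comes from hydroboration of a C14 isopropenyl group, and the butanoate from the C11 hydroxyl.
2. The oxonene comes from ring-closing metathesis (C6=C7) of a C3 but-3-enyl arm and a C9 methallyl arm; C3 is set by chelation-controlled MeMgBr addition to a C3 ketone.
3. The all-cis tetrahydrofuran comes from two "carbon first, hydride last" operations on carboxyl-level C2 and C9 (alkynyl ketone reduction/lactonisation, then lactol ionic reduction).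
4. The cyclohexane (C1, C10–C14) is carved from a 7-oxanorbornene: syn-SN2′ methylative ring opening (C11–OH/C12–Me), conjugate addition at C14, lactonisation-driven epimerisation at C1.
5. The 7-oxanorbornene is the dearomatising Diels–Alder adduct of furan and maleic anhydride (meso, then desymmetrised); the furan oxygen ends as the butanoate oxygen. Ring order: cyclohexane, tetrahydrofuran, oxonene, oxepane.

Assumption and numbering: the target is taken exactly as the SMILES is drawn, (1S,2R,3S,9R,10R,11R,12R,14S,15R,6Z), with H1, H2, H9 and H10 all cis on the tetrahydrofuran; cyclohexane = C1, C10, C11(O), C12(Me), C13, C14; tetrahydrofuran = C1–C2–O–C9–C10; oxonene = C2–C3(Me)–C4–C5–C6=C7(Me)–C8–C9–O; oxepane = C3–O–C16–C15(Me)–C14–C1–C2.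

**Route**

Step 1
Reactants: 1 furan; 2 maleic anhydride
Product: 3 exo meso 7-oxanorbornene anhydride
Conditions: Et2O, rt, 48 h (adduct crystallises)
Reagents that add atoms: none
Why: Diels–Alder cycloaddition in which furan gives up its aromaticity as the diene, the reversible reaction delivering the crystalline exo adduct whose carbonyl carbons (C2, C9) are syn to the oxygen bridge (the future C11 oxygen), so that C1, C10, C11 and C14 are fixed relative to one another in a meso compound.

Step 2
Reactants: 3 exo meso 7-oxanorbornene anhydride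
Product: 4 (1R,2S,3R,4S) hemiester with the methyl ester on C1 and the acid on C10
Conditions: MeOH (3 equiv), quinidine (1.1 equiv), PhMe/CCl4 1:1, −55 °C, 60 h; 2 M HCl wash
Reagents that add atoms: methanol, SMILES CO
Why: alkaloid-mediated desymmetrising methanolysis of a meso anhydride (Bolm), in which the quinidine–methanol complex opens one enantiotopic carbonyl (the one on C1) and so sets the absolute configuration of C1, C10, C11 and C14, quinine giving the antipode.

Step 3
Reactants: 4 hemiester
Product: 6 conjugated hydroxy enoate acid (C1=C14), via ring-opened hydroxy hemiester 5 (not isolated)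
Conditions: PdCl2(MeCN)2 (5 mol %), (R)-Tol-BINAP (5 mol %), Zn(OTf)2 (10 mol %), Me2Zn (3.5 equiv), ClCH2CH2Cl, 40 °C; then MeOH, NaOMe (6 equiv), rt; 1 M HCl to pH 3
Reagents that add atoms: dimethylzinc, SMILES C[Zn]C
Why: Lautens-type palladium-catalysed alkylative ring opening, in which a cationic divalent methylpalladium species adds across C12=C13 from the exo face and β-oxygen elimination cleaves C14–O so that the new C12 methyl is cis to the C11 hydroxyl (syn SN2′) with the chiral ligand choosing the alkene carbon on the side of the acid-bearing C10 (its antipode would give the regioisomer), followed by base-mediated migration of the C13=C14 alkene into conjugation with the C2 ester while the C9 carboxylate keeps C10–H non-acidic and C10 intact.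

Step 4
Reactants: 6 conjugated hydroxy enoate acid
Product: 7 C14 isopropenyl adduct (C1 epimer mixture)
Conditions: CH2=C(CH3)MgBr (5 equiv), CuBr·SMe2 (20 mol %), Me3SiCl (6 equiv), THF, −78 → −20 °C; 1 M HCl
Reagents that add atoms: isopropenylmagnesium bromide, SMILES CC(=C)[Mg]Br
Why: copper-catalysed conjugate (1,4-) addition of a Grignard reagent to the cyclohexene carboxylate (two equivalents are spent on OH and CO2H), the isopropenyl group entering C14 anti to the three cis substituents on C10, C11 and C12, while C1 is protonated unselectively and is corrected in step 5.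

Step 5
Reactants: 7 C14 isopropenyl adduct
Product: 8 bridged γ-lactone acid (C2 lactonised onto the C11 oxygen)
Conditions: 1,5,7-triazabicyclo[4.4.0]dec-5-ene (TBD, 1.5 equiv), PhMe, 90 °C, 4 Å molecular sieves; 1 M HCl
Reagents that add atoms: none
Why: guanidine-base-mediated ester epimerisation coupled to intramolecular transesterification (lactonisation) under thermodynamic control, since only the C1 epimer whose ester is cis (1,3-diaxial) to the C11 hydroxyl can close the bridged γ-lactone, which drains the equilibrium and fixes C1 with C2 cis to C9 and trans to the C14 isopropenyl group.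

Step 6
Reactants: 8 bridged γ-lactone acid
Product: 9 C2 alkynyl ketone hydroxy acid
Conditions: LiC≡CSiMe3 (3.2 equiv), THF, −78 °C, 1 h; AcOH quench at −78 °C
Reagents that add atoms: lithium (trimethylsilyl)acetylide, SMILES [Li]C#C[Si](C)(C)C
Why: nucleophilic addition of a lithium acetylide to a lactone, which stops after one addition because the tetrahedral lithium alkoxide is stable at −78 °C (the first equivalent is consumed by the acid) and which leaves the bridgehead C1 unable to enolise until the cold quench.

Step 7
Reactants: 9 C2 alkynyl ketone hydroxy acid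
Product: 11 cis-fused alkynyl γ-lactone (C2–O–C9 ring closed), via propargylic hydroxy acid 10 (not isolated)
Conditions: RuCl[(R,R)-TsDPEN](p-cymene) (2 mol %), HCO2H/Et3N 5:2, CH2Cl2, rt; then 40 °C
Reagents that add atoms: none
Why: Noyori asymmetric transfer hydrogenation of an alkynyl ketone, in which the (R,R)-catalyst delivers hydride under reagent control to give the (2R) carbinol (H2 cis to H1), after which the cis γ-hydroxy acid lactonises onto the C9 acid in the acidic medium to give the cis-fused lactone.

Step 8
Reactants: 11 cis-fused alkynyl γ-lactone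
Product: 12 C9 methallyl lactol
Conditions: CH2=C(CH3)CH2MgCl (2.5 equiv), THF, −78 °C; sat. NH4Cl
Reagents that add atoms: 2-methylallylmagnesium chloride, SMILES CC(=C)C[Mg]Cl
Why: Grignard addition to a γ-lactone stopped at the lactol stage (the tetrahedral magnesium alkoxide persists at −78 °C and the first equivalent deprotonates C11–OH), which places C8 and C7 on C9 as the methallyl group.

Step 9
Reactants: 12 C9 methallyl lactol
Product: 13 all-cis tetrahydrofuran with C2 silylalkynyl arm and C9 methallyl arm
Conditions: Et3SiH (5 equiv), BF3·OEt2 (2.5 equiv), CH2Cl2, −78 → −40 °C; sat. NaHCO3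
Reagents that add atoms: none
Why: Kishi-type ionic reduction of a lactol, in which BF3 generates the bicyclic oxocarbenium ion at C9 and triethylsilane delivers hydride from the convex face (the face of H10), so that H9 is cis to H10 and the methallyl arm ends on the concave face cis to the alkynyl arm, completing the all-cis tetrahydrofuran.

Step 10
Reactants: 13 silylalkynyl tetrahydrofuran
Product: 14 terminal alkyne
Conditions: K2CO3 (0.3 equiv), MeOH, rt
Reagents that add atoms: none
Why: base-catalysed methanolysis of the alkynyl C–Si bond (protodesilylation), which touches no stereocentre.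

Step 11
Reactants: 14 terminal alkyne
Product: 15 C3 methyl ketone
Conditions: (Ph3P)AuNTf2 (3 mol %), H2O (5 equiv), 1,4-dioxane, 60 °C
Reagents that add atoms: water, SMILES O
Why: monovalent-gold-catalysed Markovnikov hydration of a terminal alkyne to the methyl ketone, which leaves the 1,1-disubstituted alkenes untouched and creates no stereocentre.

Step 12
Reactants: 15 C3 methyl ketone
Product: 17 C3 but-3-enyl ketone, via dilithium enolate 16 (not isolated)
Conditions: LiN(i-Pr)2 (2.2 equiv), THF, −78 °C; then CH2=CHCH2Br (1.3 equiv), −78 → −30 °C; sat. NH4Cl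
Reagents that add atoms: allyl bromide, SMILES C=CCBr
Why: kinetic enolate alkylation, in which the second equivalent of amide base removes a proton from the methyl group instead of the hindered α-alkoxy methine C2–H (the first equivalent forms the C11 alkoxide) and the lithium enolate is C-allylated by SN2 displacement, extending C4 to the but-3-enyl chain without touching C2.

Step 13
Reactants: 17 C3 but-3-enyl ketone
Product: 18 (3S) tertiary alcohol
Conditions: MeMgBr (3.5 equiv), CH2Cl2, −78 °C; sat. NH4Cl
Reagents that add atoms: methylmagnesium bromide, SMILES C[Mg]Br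
Why: chelation-controlled (Cram chelate) Grignard addition, in which magnesium bridges the ketone oxygen and the ring oxygen on C2 and the methyl group attacks from the side of H2, anti to C1, which sets C3 as (S).

Step 14
Reactants: 18 (3S) tertiary alcohol
Product: 19 oxonene diol (6Z)
Conditions: second-generation Grubbs catalyst (10 mol %), CH2Cl2 (0.002 M), 40 °C
Reagents that add atoms: none
Why: ring-closing olefin metathesis between the terminal vinyl group and the methallyl 1,1-disubstituted alkene held cis on the tetrahydrofuran, which closes the nine-membered oxonene with the ring-enforced Z trisubstituted C6=C7 alkene, the more hindered isopropenyl group (which could only give an eight-membered carbocycle) staying out.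

Step 15
Reactants: 19 oxonene diol
Product: 20 C11 butanoate
Conditions: (n-PrCO)2O (1.5 equiv), Et3N, DMAP (0.1 equiv), CH2Cl2, rt
Reagents that add atoms: butanoic anhydride, SMILES CCCC(=O)OC(=O)CCC
Why: DMAP-catalysed acyl transfer (Steglich-type acylation) to the secondary C11 hydroxyl, the tertiary C3 hydroxyl being inert under these conditions.

Step 16
Reactants: 20 C11 butanoate
Product: 22 (15R) primary alcohol, via alkylborane 21 (not isolated)
Conditions: 9-BBN (2.5 equiv), THF, 0 °C → rt; then 30% H2O2, 3 M aq NaOAc, 0 °C → rt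
Reagents that add atoms: hydrogen peroxide, SMILES OO
Why: anti-Markovnikov hydroboration–oxidation with a bulky dialkylborane, which selects the 1,1-disubstituted isopropenyl alkene over the trisubstituted ring alkene and adds to the rotamer in which H14 eclipses the alkene from the face remote from the more substituted neighbour C1 (Houk-type model), giving the (15R) primary alcohol.

Step 17
Reactants: 22 (15R) primary alcohol
Product: 24 target CNP0209450.4, via primary triflate 23 (not isolated)
Conditions: Tf2O (1.1 equiv), 2,6-lutidine (3 equiv), CH2Cl2, −78 → 0 °C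
Reagents that add atoms: none
Why: selective triflation of the primary alcohol followed by intramolecular Williamson-type SN2 etherification (7-exo-tet) by the tertiary C3 hydroxyl, a ring closure precedented in asbestinin synthesis, which forms the oxepane without touching any stereocentre.

**Compound list**

1 | furan | c1ccoc1 | starting material
2 | maleic anhydride | O=C1OC(=O)C=C1 | starting material
3 | exo-7-oxabicyclo[2.2.1]hept-5-ene-2,3-dicarboxylic anhydride, meso, carbonyl carbons syn to the oxygen bridge | O1[C@H]2[C@@H]3[C@@H](C(=O)OC3=O)[C@@H]1C=C2 | intermediate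
4 | (1R,2S,3R,4S)-3-(methoxycarbonyl)-7-oxabicyclo[2.2.1]hept-5-ene-2-carboxylic acid (ester carbon = C2 on C1, acid carbon = C9 on C10) | O1[C@H]2[C@@H](C(=O)O)[C@@H](C(=O)OC)[C@@H]1C=C2 | intermediate
5 | all-cis cyclohex-13-ene hemiester: C1–CO2Me, C10–CO2H, C11–OH and C12–CH3 on one face | O[C@H]1[C@@H](C(=O)O)[C@@H](C(=O)OC)C=C[C@H]1C | intermediate
6 | conjugated hemiester: C1=C14 enoate (CO2Me), C10–CO2H, C11–OH and C12–CH3 mutually cis | O[C@H]1[C@@H](C(=O)O)C(C(=O)OC)=CC[C@H]1C | intermediate
7 | C14 isopropenyl adduct, isopropenyl trans to the C10, C11 and C12 substituents, both C1 epimers (C1 left open) | O[C@H]1[C@@H](C(=O)O)C(C(=O)OC)[C@@H](C[C@H]1C)C(C)=C | intermediate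
8 | bridged γ-lactone acid: C2(=O)–O–C11 across the cis-1,3 positions, C10–CO2H and C12–CH3 cis to the bridge, C14 isopropenyl trans | O1[C@H]2[C@@H](C(=O)O)[C@@H](C1=O)[C@@H](C[C@H]2C)C(C)=C | intermediate
9 | alkynyl ketone: C1–C(=O)–C≡C–SiMe3, C10–CO2H, C11–OH and C12–CH3 all cis, C14 isopropenyl trans | O[C@H]1[C@@H](C(=O)O)[C@@H](C(=O)C#C[Si](C)(C)C)[C@@H](C[C@H]1C)C(C)=C | intermediate
10 | (2R) propargylic alcohol of 9 | O[C@H]1[C@@H](C(=O)O)[C@@H]([C@@H](O)C#C[Si](C)(C)C)[C@@H](C[C@H]1C)C(C)=C | intermediate
11 | cis-fused γ-lactone C9(=O)–O–C2H(C≡CSiMe3), H2 cis to H1 and H10, free C11–OH | O[C@H]1[C@@H]2[C@H]([C@@H](C[C@H]1C)C(C)=C)[C@H](C#C[Si](C)(C)C)OC2=O | intermediate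
12 | lactol: C9 of 11 as C(OH)(CH2C(CH3)=CH2), both anomers (C9 left open) | O[C@H]1[C@@H]2[C@H]([C@@H](C[C@H]1C)C(C)=C)[C@H](C#C[Si](C)(C)C)OC2(O)CC(C)=C | intermediate
13 | all-cis tetrahydrofuran: C2–C≡CSiMe3 and C9–CH2C(CH3)=CH2 cis, H1, H2, H9 and H10 on one face | O[C@H]1[C@@H]2[C@H]([C@@H](C[C@H]1C)C(C)=C)[C@H](C#C[Si](C)(C)C)O[C@@H]2CC(C)=C | intermediate
14 | terminal alkyne (C2–C≡CH) | O[C@H]1[C@@H]2[C@H]([C@@H](C[C@H]1C)C(C)=C)[C@H](C#C)O[C@@H]2CC(C)=C | intermediate
15 | methyl ketone (C2–C(=O)CH3) | O[C@H]1[C@@H]2[C@H]([C@@H](C[C@H]1C)C(C)=C)[C@H](C(C)=O)O[C@@H]2CC(C)=C | intermediate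
16 | dilithium C11-alkoxide C3-enolate of 15 | [Li]O[C@H]1[C@@H]2[C@H]([C@@H](C[C@H]1C)C(C)=C)[C@H](C(=C)O[Li])O[C@@H]2CC(C)=C | intermediate
17 | but-3-enyl ketone (C2–C(=O)CH2CH2CH=CH2) | O[C@H]1[C@@H]2[C@H]([C@@H](C[C@H]1C)C(C)=C)[C@H](C(=O)CCC=C)O[C@@H]2CC(C)=C | intermediate
18 | (3S) tertiary alcohol: C3(OH)(CH3)(but-3-enyl) | O[C@H]1[C@@H]2[C@H]([C@@H](C[C@H]1C)C(C)=C)[C@H]([C@@](C)(O)CCC=C)O[C@@H]2CC(C)=C | intermediate
19 | oxonene diol: nine-membered ring C2–C3–C4–C5–C6=C7(CH3)–C8–C9–O, 6Z, free C3–OH and C11–OH, C14 isopropenyl | O[C@H]1[C@@H]2[C@H]([C@@H](C[C@H]1C)C(C)=C)[C@H]3O[C@@H]2C/C(C)=C\CC[C@]3(C)O | intermediate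
20 | C11 butanoate of 19 | CCCC(=O)O[C@H]1[C@@H]2[C@H]([C@@H](C[C@H]1C)C(C)=C)[C@H]3O[C@@H]2C/C(C)=C\CC[C@]3(C)O | intermediate
21 | (15S) C16 9-borabicyclo[3.3.1]non-9-yl borane | CCCC(=O)O[C@H]1[C@@H]2[C@H]([C@@H](C[C@H]1C)[C@@H](C)CB4C5CCCC4CCC5)[C@H]3O[C@@H]2C/C(C)=C\CC[C@]3(C)O | intermediate
22 | (15R) primary alcohol (C16–OH) | CCCC(=O)O[C@H]1[C@@H]2[C@H]([C@@H](C[C@H]1C)[C@@H](C)CO)[C@H]3O[C@@H]2C/C(C)=C\CC[C@]3(C)O | intermediate
23 | C16 triflate of 22 | CCCC(=O)O[C@H]1[C@@H]2[C@H]([C@@H](C[C@H]1C)[C@@H](C)COS(=O)(=O)C(F)(F)F)[C@H]3O[C@@H]2C/C(C)=C\CC[C@]3(C)O | intermediate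
24 | CNP0209450.4, (1S,2R,3S,9R,10R,11R,12R,14S,15R,6Z) | CCCC(=O)O[C@H]1[C@@H]2[C@@H]3[C@@H](C[C@H]1C)[C@@H](C)CO[C@@]1(C)CC/C=C(/C)C[C@H]2O[C@H]31 | target

**Step count and risks**

Total step count: 17. Longest linear sequence: 17 steps (the route is linear from 1 and 2).

Three steps most likely to fail:

Step 3. The ring opening is run on a substrate that carries a free acid, can revert to furan on warming, and relies on the ligand alone to choose between two nearly equivalent alkene carbons. The sense of the alkaloid in step 2 and of the ligand here rests on analogy and must be confirmed on the first batch. The fallback sets out from 3 and comes back at 6. Reduce 3 with LiAlH4 to the meso diol F1 and silylate it (TBSCl, imidazole) to the bis-silyl ether F2, a neutral meso substrate of the class for which the palladium/dialkylzinc opening was developed and which cannot undergo retro-Diels–Alder. The PdCl2(MeCN)2/Tol-BINAP/Me2Zn opening, run with the ligand enantiomer that delivers the (11R,12R) product, is then a true desymmetrisation and gives the cyclohexenol F3. n-Bu4NF frees the triol F4, and TEMPO/NaOCl/NaClO2 oxidises the two primary alcohols to the hydroxy diacid F5. On warming with TsOH this closes to the bridged lactone acid F6, because only the C2 carboxyl can reach the C11 hydroxyl, so the two carboxyls are told apart without the alkaloid step. NaOMe in MeOH opens F6 to the methyl ester and conjugates the alkene, which gives 6.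

Step 14. A trisubstituted Z alkene has to form in a nine-membered ring on the concave face, with a third alkene present. The fallback sets out from 15 and comes back at 19. Alkylate the enolate of 15 with (E)-1-(allyloxy)-4-bromobut-2-ene instead of allyl bromide to give the relay ketone F7, and add MeMgBr under chelation to give the relay tertiary alcohol F8. With the second-generation Grubbs catalyst, ruthenium loads on the unhindered allyl ether, expels 2,5-dihydrofuran and is thereby placed on C6, from where the cis-disposed methallyl alkene is the partner within reach. This relay ring-closing metathesis gives 19.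

Step 16. The C15 configuration rests on acyclic substrate control. The fallback sets out from 20 and comes back at 22, correcting the centre by epimerisation instead of facial selectivity. Hydroborate 20 as before and separate 22 from the (15S) alcohol F9. Oxidise F9 with Dess–Martin periodinane to the (15S) aldehyde F10, equilibrate C15 through the enol with DBU to the (15R) aldehyde F11, and reduce the mixture with NaBH4 (the butanoate survives) to 22, recycling recovered F9.

Further compounds
F1 | step 3 | meso exo-5,6-bis(hydroxymethyl)-7-oxabicyclo[2.2.1]hept-2-ene | O1[C@H]2[C@@H](CO)[C@@H](CO)[C@@H]1C=C2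
F2 | step 3 | bis(tert-butyldimethylsilyl) ether of F1, meso | O1[C@H]2[C@@H](CO[Si](C)(C)C(C)(C)C)[C@@H](CO[Si](C)(C)C(C)(C)C)[C@@H]1C=C2
F3 | step 3 | all-cis cyclohex-13-enol: C11–OH, C12–CH3, C10–CH2OTBS and C1–CH2OTBS on one face | O[C@H]1[C@@H](CO[Si](C)(C)C(C)(C)C)[C@@H](CO[Si](C)(C)C(C)(C)C)C=C[C@H]1C
F4 | step 3 | all-cis triol from F3 | O[C@H]1[C@@H](CO)[C@@H](CO)C=C[C@H]1C
F5 | step 3 | all-cis hydroxy diacid (C1–CO2H, C10–CO2H, C11–OH, C12–CH3) | O[C@H]1[C@@H](C(=O)O)[C@@H](C(=O)O)C=C[C@H]1C
F6 | step 3 | bridged γ-lactone acid: C2(=O)–O–C11, C10–CO2H, C13=C14 | O1[C@H]2[C@@H](C(=O)O)[C@@H](C1=O)C=C[C@H]2C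
F7 | step 14 | relay ketone: C2–C(=O)CH2CH2CH=CH–CH2–O–allyl (E) | O[C@H]1[C@@H]2[C@H]([C@@H](C[C@H]1C)C(C)=C)[C@H](C(=O)CC/C=C/COCC=C)O[C@@H]2CC(C)=C
F8 | step 14 | (3S) relay tertiary alcohol | O[C@H]1[C@@H]2[C@H]([C@@H](C[C@H]1C)C(C)=C)[C@H]([C@@](C)(O)CC/C=C/COCC=C)O[C@@H]2CC(C)=C
F9 | step 16 | (15S) epimer of 22 | CCCC(=O)O[C@H]1[C@@H]2[C@H]([C@@H](C[C@H]1C)[C@H](C)CO)[C@H]3O[C@@H]2C/C(C)=C\CC[C@]3(C)O
F10 | step 16 | (15S) C16 aldehyde | CCCC(=O)O[C@H]1[C@@H]2[C@H]([C@@H](C[C@H]1C)[C@H](C)C=O)[C@H]3O[C@@H]2C/C(C)=C\CC[C@]3(C)O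
F11 | step 16 | (15R) C16 aldehyde | CCCC(=O)O[C@H]1[C@@H]2[C@H]([C@@H](C[C@H]1C)[C@@H](C)C=O)[C@H]3O[C@@H]2C/C(C)=C\CC[C@]3(C)O
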